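3 questions stood on one flask, followed on Thursday up to 6.00 min and asked about at 5.0 s and 12 min.

| setting | Thursday's | flask |
|---|---|---|
| starting material | 0.20 M | 0.20 M |
| first nucleophile | 2 equiv | 2.00 equiv |
| second nucleophile | 1.2 equiv | 1.20 equiv |
| protic impurity | 4 mM | 4.00 mM |
| remark | the very flask that is asked about, followed so far |  |
| time |  | 12 min |
Thursday's run (percent of the starting material charged)

| time / min | other capture product / % | target / % | starting material / % |
|---|---|---|---|
| 0.500 | 15 | 8 | 78 |
| 1.50 | 40 | 7 | 49 |
| 3.00 | 60 | 6 | 36 |
| 4.00 | 64 | 7 | 28 |
| 6.00 | 72 | 5 | 19 |

(scatter of a reading: 2 percentage points)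
- ratio of other capture product to target at 5.0 s
- ratio of other capture product to target at 12 min
- which of other capture product and target there is more of at 12 min


I took the loss of starting material as first order in [second nucleophile], read as its charge less the other capture product formed. The loss of starting material is then pseudo-first-order at any moment. From the fall between 3.00 min and 6.00 min, with [second nucleophile] read at 4.00 min, I got 1.90 L mol⁻¹ min⁻¹, the capture constant: first-order loss rate of starting material divided by [second nucleophile]. Holding [second nucleophile] at the 0.0960 M so reckoned for 6.00 min, I estimated 6.35 % starting material at 12 min. With target at its 3.00 min reading and the remainder counted as other capture product, my ratio was 14.6.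

The forecast gave 0.7 at 5.0 s and 15 at 12 min, with other capture product ahead at 12 min, and saw target as “a short burst”.

The flask gave 2.32 and 14.4, with other capture product ahead at 12 min.

    starting material + target → side product (k = 0.00964 L mol⁻¹ s⁻¹)
    second nucleophile + protic impurity → quenched reagent (k = 9.57 L mol⁻¹ s⁻¹)
    second nucleophile + intermediate → other capture product (k = 5.62 L mol⁻¹ s⁻¹)
    first nucleophile → decomposed reagent (k = 0.0318 s⁻¹)
    first nucleophile + intermediate → target (k = 1.54 L mol⁻¹ s⁻¹)
    starting material ⇌ intermediate (K = 0.00721, k = 0.0320 s⁻¹)

The early ratio was 2.32, not 0.7, and at 0.350 min in this flask first nucleophile, which with intermediate gives target, had a half-life of 0.36 min by its decomposition step. With 28.4 % of the second nucleophile's charge left at 12.0 min in this flask, the capture constant gives starting material a half-life of 5.35 min; 5.92 % of it stood there at that time, and other capture product went from 84.0 % then to 89.7 % at 120 min.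

In the neighbour flask with 2.00 equiv of second nucleophile, holding [second nucleophile] at its excess over the starting material, 0.200 M, the constant gives 1.04 % starting material at 12 min. That flask computed to 0.42 %, less than my figure, with a ratio of 16.7.

The data are calculated with made-up constants, noise included.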